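**Retrosynthetic overview**

1. The target is numbered as a 1,7-dioxacyclotetradec-3-ene-2,8,11-trione (O1, C2 to C6, O7, C8 to C14, side chain C1′ to C5′). The last operations are removal of the silyl group from O5 and conversion of a C1′–C2′ carboxymethyl group into the (E)-propenyl ketone.
2. The key disconnection is C11–C12 (ring ketone carbon to ring CH2). C9 carries the C8 carboxyl and two CH2–C(=O) arms (C10–C11 in the ring, C1′–C2′ in the side chain), so it is a hidden 3-carboxyglutaric unit. In a six-membered glutaric anhydride both arms are the same, and a tethered C12 alkylzinc that opens one anhydride carbonyl closes the 14-membered ring, makes the C11 ketone, sets C9 and frees C2′ as an acid.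
3. The anhydride ring comes from a cyclopent-3-ene-1-carboxylate ester on O7 (ozonolysis, Pinnick oxidation, cyclodehydration).
4. The Z-C3=C4 bond comes from an ynoate by semi-hydrogenation. The C4–C5 bond comes from Felkin–Anh addition of a propiolate acetylide (ester of the C12–C14 unit from (S)-butane-1,3-diol) to a lactaldehyde from ethyl (S)-lactate (C6).
5. Ring order: cyclopentene (bought), then the temporary six-membered anhydride (step 13), then the 14-membered macrodiolide (step 14), the only ring of the target.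

Key step: step 14

Assumption: which antipode of the phosphinooxazoline ligand selects the anhydride carbonyl that leads to 9R cannot be assigned in advance; a test run with both would decide which is used.

**Route**

Step 1
Reactants: 1 (S)-butane-1,3-diol
Product: 2 (3S)-3-hydroxybutyl 4-methylbenzenesulfonate
Conditions: TsCl (1.0 equiv), Et3N, CH2Cl2, −20 °C
Reagents that add atoms: 4-toluenesulfonyl chloride, Cc1ccc(cc1)S(Cl)(=O)=O
Why: Sulfonylation is much faster at the primary hydroxyl than at the hindered secondary one at low temperature, and the chiral-pool stereocentre is not touched.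

Step 2
Reactants: 2 (3S)-3-hydroxybutyl 4-methylbenzenesulfonate; 3 prop-2-ynoic acid
Product: 4 (2S)-4-(tosyloxy)butan-2-yl prop-2-ynoate
Conditions: DCC, DMAP (5 mol %), CH2Cl2, −20 to 0 °C
Reagents that add atoms: none
Why: Steglich esterification acylates the secondary alcohol with retention (the C–O bond of the stereocentre is not broken), and low temperature with little DMAP keeps the catalyst from adding to the ynoate.

Step 3
Reactants: 5 ethyl (S)-2-hydroxypropanoate
Product: 6 ethyl (2S)-2-[(triethylsilyl)oxy]propanoate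
Conditions: Et3SiCl, imidazole, CH2Cl2, 0 °C to rt
Reagents that add atoms: chlorotriethylsilane, CC[Si](CC)(CC)Cl
Why: Standard silyl ether formation; the acid-labile triethylsilyl group is chosen because it is non-chelating and can later be removed beside a tert-butyldimethylsilyl ether.

Step 4
Reactants: 6 ethyl (2S)-2-[(triethylsilyl)oxy]propanoate
Product: 7 (2S)-2-[(triethylsilyl)oxy]propanal
Conditions: iBu2AlH, Et2O, −78 °C; aq. potassium sodium tartrate
Reagents that add atoms: none
Why: Partial ester reduction with iBu2AlH at −78 °C stops at the aluminium hemiacetal, which should give the α-silyloxy aldehyde on work-up without loss of configuration; the aldehyde is used at once.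

Step 5
Reactants: 4 (2S)-4-(tosyloxy)butan-2-yl prop-2-ynoate; 7 (2S)-2-[(triethylsilyl)oxy]propanal
Product: 9 (2S)-4-(tosyloxy)butan-2-yl (4R,5S)-4-hydroxy-5-[(triethylsilyl)oxy]hex-2-ynoate, via lithium acetylide 8 (not isolated)
Conditions: LiN(SiMe3)2, THF, −78 °C; then 7, −78 °C; aq. NH4Cl
Reagents that add atoms: none
Why: Acetylide addition to an α-silyloxy aldehyde should follow the polar Felkin–Anh model (non-chelating silyl ether, attack anti to the C–O bond), which sets the new carbinol centre as 4R (4,5-anti); the minor epimer is removed by chromatography.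

Step 6
Reactants: 9 (2S)-4-(tosyloxy)butan-2-yl (4R,5S)-4-hydroxy-5-[(triethylsilyl)oxy]hex-2-ynoate
Product: 10 (2S)-4-(tosyloxy)butan-2-yl (4R,5S)-4-[(tert-butyldimethylsilyl)oxy]-5-[(triethylsilyl)oxy]hex-2-ynoate
Conditions: TBSOTf, 2,6-lutidine, CH2Cl2, −78 to 0 °C
Reagents that add atoms: tert-butyldimethylsilyl trifluoromethanesulfonate, CC(C)(C)[Si](C)(C)OS(=O)(=O)C(F)(F)F
Why: Silylation with the silyl triflate and a hindered base protects the hindered propargylic alcohol at low temperature and blocks later lactonisation of this oxygen onto the Z-ester.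

Step 7
Reactants: 10 (2S)-4-(tosyloxy)butan-2-yl (4R,5S)-4-[(tert-butyldimethylsilyl)oxy]-5-[(triethylsilyl)oxy]hex-2-ynoate
Product: 11 (2S)-4-(tosyloxy)butan-2-yl (4R,5S)-4-[(tert-butyldimethylsilyl)oxy]-5-hydroxyhex-2-ynoate
Conditions: PPTS (cat.), MeOH/CH2Cl2, 0 °C
Reagents that add atoms: none
Why: Acid-catalysed methanolysis (selective desilylation) cleaves the triethylsilyl ether far faster than the bulkier tert-butyldimethylsilyl ether, and the linear alkyne keeps the freed hydroxyl away from the ester carbonyl.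

Step 8
Reactants: 11 (2S)-4-(tosyloxy)butan-2-yl (4R,5S)-4-[(tert-butyldimethylsilyl)oxy]-5-hydroxyhex-2-ynoate; 12 cyclopent-3-ene-1-carboxylic acid
Product: 13 (2S)-4-(tosyloxy)butan-2-yl (4R,5S)-4-[(tert-butyldimethylsilyl)oxy]-5-[(cyclopent-3-ene-1-carbonyl)oxy]hex-2-ynoate
Conditions: DCC, DMAP (cat.), CH2Cl2, 0 °C to rt
Reagents that add atoms: none
Why: Steglich esterification with an unhindered achiral acid forms the O7–C8 ester with retention and brings in C8 to C11, C1′ and C2′ as a masked 3-carboxyglutaric unit.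

Step 9
Reactants: 13 (2S)-4-(tosyloxy)butan-2-yl (4R,5S)-4-[(tert-butyldimethylsilyl)oxy]-5-[(cyclopent-3-ene-1-carbonyl)oxy]hex-2-ynoate
Product: 14 (2S)-4-(tosyloxy)butan-2-yl (2Z,4R,5S)-4-[(tert-butyldimethylsilyl)oxy]-5-[(cyclopent-3-ene-1-carbonyl)oxy]hex-2-enoate
Conditions: H2 (1 atm), Pd/CaCO3 poisoned with Pb(OAc)2, quinoline, EtOAc, rt
Reagents that add atoms: none
Why: Lindlar semi-hydrogenation adds hydrogen syn to give the Z-enoate; the alkyne binds the poisoned catalyst far more strongly than the disubstituted cyclopentene, and both neighbouring oxygens are blocked so no lactone can form.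

Step 10
Reactants: 14 (2S)-4-(tosyloxy)butan-2-yl (2Z,4R,5S)-4-[(tert-butyldimethylsilyl)oxy]-5-[(cyclopent-3-ene-1-carbonyl)oxy]hex-2-enoate
Product: 16 (2S)-4-(tosyloxy)butan-2-yl (2Z,4R,5S)-4-[(tert-butyldimethylsilyl)oxy]-5-{[4-oxo-2-(2-oxoethyl)butanoyl]oxy}hex-2-enoate, via ozonide 15 (not isolated)
Conditions: O3, CH2Cl2, −78 °C (Sudan Red 7B end point); PPh3, −78 °C to rt
Reagents that add atoms: ozone, [O-][O+]=O
Why: Ozonolysis with reductive work-up should be selective because ozone attacks the electron-rich cyclopentene much faster than the electron-poor enoate, and the dye end point prevents over-oxidation.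

Step 11
Reactants: 16 (2S)-4-(tosyloxy)butan-2-yl (2Z,4R,5S)-4-[(tert-butyldimethylsilyl)oxy]-5-{[4-oxo-2-(2-oxoethyl)butanoyl]oxy}hex-2-enoate
Product: 17 (2S)-4-(tosyloxy)butan-2-yl (2Z,4R,5S)-4-[(tert-butyldimethylsilyl)oxy]-5-{[3-carboxy-2-(carboxymethyl)propanoyl]oxy}hex-2-enoate
Conditions: NaClO2, NaH2PO4, 2-methylbut-2-ene, tBuOH/H2O, 0 °C to rt
Reagents that add atoms: sodium chlorite, [Na+].[O-]Cl=O
Why: Pinnick oxidation converts both aldehydes into acids under buffered conditions that leave the enoate, the silyl ether and the tosylate alone.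

Step 12
Reactants: 17 (2S)-4-(tosyloxy)butan-2-yl (2Z,4R,5S)-4-[(tert-butyldimethylsilyl)oxy]-5-{[3-carboxy-2-(carboxymethyl)propanoyl]oxy}hex-2-enoate
Product: 18 (2S)-4-iodobutan-2-yl (2Z,4R,5S)-4-[(tert-butyldimethylsilyl)oxy]-5-{[3-carboxy-2-(carboxymethyl)propanoyl]oxy}hex-2-enoate
Conditions: NaI, acetone, 45 °C
Reagents that add atoms: sodium iodide, [Na+].[I-]
Why: Finkelstein substitution (SN2) at the primary tosylate is driven by precipitation of sodium tosylate and involves no stereocentre; the iodide is introduced only now because it would not survive ozone.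

Step 13
Reactants: 18 (2S)-4-iodobutan-2-yl (2Z,4R,5S)-4-[(tert-butyldimethylsilyl)oxy]-5-{[3-carboxy-2-(carboxymethyl)propanoyl]oxy}hex-2-enoate
Product: 19 (2S)-4-iodobutan-2-yl (2Z,4R,5S)-4-[(tert-butyldimethylsilyl)oxy]-5-[(2,6-dioxooxane-4-carbonyl)oxy]hex-2-enoate
Conditions: DCC (1.05 equiv), CH2Cl2, 0 °C to rt; filtration
Reagents that add atoms: none
Why: Carbodiimide cyclodehydration of a 3-substituted glutaric acid; because the central carboxyl is tied up as the O7 ester, only the six-membered anhydride can form.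

Step 14
Reactants: 19 (2S)-4-iodobutan-2-yl (2Z,4R,5S)-4-[(tert-butyldimethylsilyl)oxy]-5-[(2,6-dioxooxane-4-carbonyl)oxy]hex-2-enoate
Product: 21 2-[(3Z,5R,6S,9R,14S)-5-[(tert-butyldimethylsilyl)oxy]-6,14-dimethyl-2,8,11-trioxo-1,7-dioxacyclotetradec-3-en-9-yl]acetic acid, via alkylzinc iodide 20 (not isolated)
Conditions: Zn dust (activated with BrCH2CH2Br and Me3SiCl), THF, 35 °C; then syringe-pump addition to Ni(cod)2 (15 mol %), tBu-PHOX (18 mol %, the antipode giving 21), 4-fluorostyrene (30 mol %), THF/DMA, 0 °C to rt, about 2 mM; aq. HCl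
Reagents that add atoms: none
Why: Proposed new method: zinc inserts into the primary carbon–iodine bond, zerovalent nickel bound to the P,N-ligand adds oxidatively into one acyl–oxygen bond of the six-membered anhydride to give an acylnickel carboxylate, the tethered alkylzinc transmetalates, and reductive elimination (accelerated by the electron-poor styrene) forms the C11–C12 bond and leaves the other arm as a carboxylate that cannot react again. The closest known reaction type is the nickel-, palladium- or rhodium-catalysed enantioselective alkylation of prochiral succinic and glutaric anhydrides with organozinc reagents, which is known only between two molecules. The 14-membered ring closes head to tail by acyl substitution at the anhydride carbonyl (14-exo-trig attack, then opening of the six-membered ring as the driving force), and slow addition keeps the zinc reagent dilute so that ring closure should outrun oligomerisation. The new stereocentre C9 is set by which of the two diastereotopic carbonyl groups is converted, and this should be decided in the oxidative addition by the chiral ligand as in the intermolecular precedent, with the three existing centres as a weaker second influence. The step needs chemoselectivity for the anhydride over two esters, the Z-enoate and the silyl ether (alkylzinc iodides do not add to these, and zerovalent nickel does not insert into unstrained alkyl esters), and it needs reductive elimination to beat β-hydride elimination and decarbonylation, which the styrene additive and the low temperature are meant to secure.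

Step 15
Reactants: 21 2-[(3Z,5R,6S,9R,14S)-5-[(tert-butyldimethylsilyl)oxy]-6,14-dimethyl-2,8,11-trioxo-1,7-dioxacyclotetradec-3-en-9-yl]acetic acid
Product: 22 S-ethyl 2-[(3Z,5R,6S,9R,14S)-5-[(tert-butyldimethylsilyl)oxy]-6,14-dimethyl-2,8,11-trioxo-1,7-dioxacyclotetradec-3-en-9-yl]ethanethioate
Conditions: EtSH, DCC, DMAP (5 mol %), CH2Cl2, 0 °C
Reagents that add atoms: ethanethiol, CCS
Why: Steglich thioesterification of the only free carboxyl group; C9 is not α to the activated carbonyl, so it cannot epimerise through a ketene.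

Step 16
Reactants: 22 S-ethyl 2-[(3Z,5R,6S,9R,14S)-5-[(tert-butyldimethylsilyl)oxy]-6,14-dimethyl-2,8,11-trioxo-1,7-dioxacyclotetradec-3-en-9-yl]ethanethioate; 23 (E)-prop-1-en-1-ylboronic acid
Product: 24 (3Z,5R,6S,9R,14S)-5-[(tert-butyldimethylsilyl)oxy]-6,14-dimethyl-9-[(3E)-2-oxopent-3-en-1-yl]-1,7-dioxacyclotetradec-3-ene-2,8,11-trione
Conditions: Pd2(dba)3 (2.5 mol %), P(2-furyl)3 (15 mol %), Cu(O2CC4H3S) (CuTC, 1.5 equiv), THF, 50 °C
Reagents that add atoms: none
Why: Liebeskind–Srogl coupling of a thioester with an alkenylboronic acid forms the ketone under neutral, base-free conditions with retention of the E geometry and without touching the ring ketone, the esters or C9.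

Step 17
Reactants: 24 (3Z,5R,6S,9R,14S)-5-[(tert-butyldimethylsilyl)oxy]-6,14-dimethyl-9-[(3E)-2-oxopent-3-en-1-yl]-1,7-dioxacyclotetradec-3-ene-2,8,11-trione
Product: 25 (3Z,5R,6S,9R,14S)-5-hydroxy-6,14-dimethyl-9-[(3E)-2-oxopent-3-en-1-yl]-1,7-dioxacyclotetradec-3-ene-2,8,11-trione
Conditions: HF·pyridine, pyridine, THF, 0 °C to rt
Reagents that add atoms: none
Why: Fluoride-mediated desilylation under buffered, weakly acidic conditions should free O5 without base-induced acyl migration from O7 or butenolide formation.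

**Compound list**

1 | (S)-butane-1,3-diol | C[C@H](O)CCO | starting material
2 | (3S)-3-hydroxybutyl 4-methylbenzenesulfonate | C[C@H](O)CCOS(=O)(=O)c1ccc(C)cc1 | intermediate
3 | prop-2-ynoic acid | C#CC(=O)O | starting material
4 | (2S)-4-(tosyloxy)butan-2-yl prop-2-ynoate | C#CC(=O)O[C@@H](C)CCOS(=O)(=O)c1ccc(C)cc1 | intermediate
5 | ethyl (S)-2-hydroxypropanoate | CCOC(=O)[C@H](C)O | starting material
6 | ethyl (2S)-2-[(triethylsilyl)oxy]propanoate | CCOC(=O)[C@H](C)O[Si](CC)(CC)CC | intermediate
7 | (2S)-2-[(triethylsilyl)oxy]propanal | O=C[C@H](C)O[Si](CC)(CC)CC | intermediate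
8 | lithium acetylide of 4 | [Li]C#CC(=O)O[C@@H](C)CCOS(=O)(=O)c1ccc(C)cc1 | intermediate
9 | (2S)-4-(tosyloxy)butan-2-yl (4R,5S)-4-hydroxy-5-[(triethylsilyl)oxy]hex-2-ynoate | C[C@H](O[Si](CC)(CC)CC)[C@H](O)C#CC(=O)O[C@@H](C)CCOS(=O)(=O)c1ccc(C)cc1 | intermediate
10 | (2S)-4-(tosyloxy)butan-2-yl (4R,5S)-4-[(tert-butyldimethylsilyl)oxy]-5-[(triethylsilyl)oxy]hex-2-ynoate | C[C@H](O[Si](CC)(CC)CC)[C@H](O[Si](C)(C)C(C)(C)C)C#CC(=O)O[C@@H](C)CCOS(=O)(=O)c1ccc(C)cc1 | intermediate
11 | (2S)-4-(tosyloxy)butan-2-yl (4R,5S)-4-[(tert-butyldimethylsilyl)oxy]-5-hydroxyhex-2-ynoate | C[C@H](O)[C@H](O[Si](C)(C)C(C)(C)C)C#CC(=O)O[C@@H](C)CCOS(=O)(=O)c1ccc(C)cc1 | intermediate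
12 | cyclopent-3-ene-1-carboxylic acid | OC(=O)C1CC=CC1 | starting material
13 | (2S)-4-(tosyloxy)butan-2-yl (4R,5S)-4-[(tert-butyldimethylsilyl)oxy]-5-[(cyclopent-3-ene-1-carbonyl)oxy]hex-2-ynoate | C[C@H](OC(=O)C1CC=CC1)[C@H](O[Si](C)(C)C(C)(C)C)C#CC(=O)O[C@@H](C)CCOS(=O)(=O)c1ccc(C)cc1 | intermediate
14 | (2S)-4-(tosyloxy)butan-2-yl (2Z,4R,5S)-4-[(tert-butyldimethylsilyl)oxy]-5-[(cyclopent-3-ene-1-carbonyl)oxy]hex-2-enoate | C[C@H](OC(=O)C1CC=CC1)[C@H](O[Si](C)(C)C(C)(C)C)/C=C\C(=O)O[C@@H](C)CCOS(=O)(=O)c1ccc(C)cc1 | intermediate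
15 | ozonide of 14 (6,7,8-trioxabicyclo[3.2.1]octane-3-carboxylate ester, mixture at the ozonide carbons) | C[C@H](OC(=O)C1CC2OOC(C1)O2)[C@H](O[Si](C)(C)C(C)(C)C)/C=C\C(=O)O[C@@H](C)CCOS(=O)(=O)c1ccc(C)cc1 | intermediate
16 | (2S)-4-(tosyloxy)butan-2-yl (2Z,4R,5S)-4-[(tert-butyldimethylsilyl)oxy]-5-{[4-oxo-2-(2-oxoethyl)butanoyl]oxy}hex-2-enoate | C[C@H](OC(=O)C(CC=O)CC=O)[C@H](O[Si](C)(C)C(C)(C)C)/C=C\C(=O)O[C@@H](C)CCOS(=O)(=O)c1ccc(C)cc1 | intermediate
17 | (2S)-4-(tosyloxy)butan-2-yl (2Z,4R,5S)-4-[(tert-butyldimethylsilyl)oxy]-5-{[3-carboxy-2-(carboxymethyl)propanoyl]oxy}hex-2-enoate | C[C@H](OC(=O)C(CC(=O)O)CC(=O)O)[C@H](O[Si](C)(C)C(C)(C)C)/C=C\C(=O)O[C@@H](C)CCOS(=O)(=O)c1ccc(C)cc1 | intermediate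
18 | (2S)-4-iodobutan-2-yl (2Z,4R,5S)-4-[(tert-butyldimethylsilyl)oxy]-5-{[3-carboxy-2-(carboxymethyl)propanoyl]oxy}hex-2-enoate | C[C@H](OC(=O)C(CC(=O)O)CC(=O)O)[C@H](O[Si](C)(C)C(C)(C)C)/C=C\C(=O)O[C@@H](C)CCI | intermediate
19 | (2S)-4-iodobutan-2-yl (2Z,4R,5S)-4-[(tert-butyldimethylsilyl)oxy]-5-[(2,6-dioxooxane-4-carbonyl)oxy]hex-2-enoate | C[C@H](OC(=O)C1CC(=O)OC(=O)C1)[C@H](O[Si](C)(C)C(C)(C)C)/C=C\C(=O)O[C@@H](C)CCI | intermediate
20 | alkylzinc iodide from 19 (iodozinc in place of iodine) | C[C@H](OC(=O)C1CC(=O)OC(=O)C1)[C@H](O[Si](C)(C)C(C)(C)C)/C=C\C(=O)O[C@@H](C)CC[Zn]I | intermediate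
21 | 2-[(3Z,5R,6S,9R,14S)-5-[(tert-butyldimethylsilyl)oxy]-6,14-dimethyl-2,8,11-trioxo-1,7-dioxacyclotetradec-3-en-9-yl]acetic acid | OC(=O)C[C@H]1CC(=O)CC[C@H](C)OC(=O)/C=C\[C@@H](O[Si](C)(C)C(C)(C)C)[C@H](C)OC1=O | intermediate
22 | S-ethyl 2-[(3Z,5R,6S,9R,14S)-5-[(tert-butyldimethylsilyl)oxy]-6,14-dimethyl-2,8,11-trioxo-1,7-dioxacyclotetradec-3-en-9-yl]ethanethioate | CCSC(=O)C[C@H]1CC(=O)CC[C@H](C)OC(=O)/C=C\[C@@H](O[Si](C)(C)C(C)(C)C)[C@H](C)OC1=O | intermediate
23 | (E)-prop-1-en-1-ylboronic acid | C/C=C/B(O)O | starting material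
24 | (3Z,5R,6S,9R,14S)-5-[(tert-butyldimethylsilyl)oxy]-6,14-dimethyl-9-[(3E)-2-oxopent-3-en-1-yl]-1,7-dioxacyclotetradec-3-ene-2,8,11-trione | C/C=C/C(=O)C[C@H]1CC(=O)CC[C@H](C)OC(=O)/C=C\[C@@H](O[Si](C)(C)C(C)(C)C)[C@H](C)OC1=O | intermediate
25 | (3Z,5R,6S,9R,14S)-5-hydroxy-6,14-dimethyl-9-[(3E)-2-oxopent-3-en-1-yl]-1,7-dioxacyclotetradec-3-ene-2,8,11-trione | C/C=C/C(=O)C[C@H]1CC(=O)CC[C@H](C)OC(=O)/C=C\[C@@H](O)[C@H](C)OC1=O | target

**Totals**

Total step count: 17. Longest linear sequence: 15 steps (steps 1, 2 and 5 to 17, or steps 3 to 17).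

**Steps most likely to fail**

1. Step 14. The risk is insufficient discrimination between the two anhydride carbonyls (wrong C9 epimer), or intermolecular acylation, β-hydride elimination or decarbonylation outrunning ring closure. The fallback uses known chemistry, sets out from 19 and returns at 21, and separates the two tasks of the key step. Anhydride 19 is opened with 4-methoxybenzyl alcohol under a cinchona-alkaloid squaramide catalyst in MTBE at −20 °C (organocatalytic desymmetrising alcoholysis of a 3-substituted glutaric anhydride, using the pseudo-enantiomer that places the ester on the future C2′ arm), which should give the 4-methoxybenzyl hemiester F1. The free acid is converted with EtSH, DCC and DMAP into the S-ethyl thioester F2. Zinc insertion (Zn dust, THF, 35 °C) gives the alkylzinc iodide F3. Under high dilution with PdCl2(PPh3)2 in toluene/THF, F3 should close the C11–C12 bond by Fukuyama thioester–organozinc coupling to the macrocyclic 4-methoxybenzyl ester F4. Brief treatment with CF3CO2H in CH2Cl2 at 0 °C cleaves the benzylic ester and returns the route to acid 21.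

2. Step 5. The risk is poor facial selectivity in the acetylide addition, so that the 4-epimer forms in quantity. The fallback sets out from 9 (as the epimer mixture) and returns at 9. Dess–Martin oxidation should give the ynone F5. Reagent-controlled reduction with (S)-Alpine-Borane (B-isopinocampheyl-9-BBN from (−)-α-pinene, which by analogy with simple alkynyl ketones should deliver the 4R carbinol) then restores 9 as one diastereomer.

3. Step 15. The risk is conjugate addition of the thiol to the Z-enoate, or thiolate-induced Z to E isomerisation, during thioesterification. The fallback sets out from 21 and returns at 24, bypassing 22. Acid 21 is converted under neutral conditions with 1-chloro-N,N,2-trimethylprop-1-en-1-amine (CH2Cl2, 0 °C) into the acid chloride F6. Acyl Suzuki–Miyaura coupling with 23 (Pd(PPh3)4, Cs2CO3, dry toluene) should then give 24 directly.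

**Further compounds**

F1 | step 14 | 4-methoxybenzyl hemiester from 19 (ester on the future C2′ arm, free acid on the future C11 arm, R at the branching carbon) | COc1ccc(COC(=O)C[C@@H](CC(=O)O)C(=O)O[C@@H](C)[C@H](O[Si](C)(C)C(C)(C)C)/C=C\C(=O)O[C@@H](C)CCI)cc1
F2 | step 14 | S-ethyl thioester of F1 | COc1ccc(COC(=O)C[C@@H](CC(=O)SCC)C(=O)O[C@@H](C)[C@H](O[Si](C)(C)C(C)(C)C)/C=C\C(=O)O[C@@H](C)CCI)cc1
F3 | step 14 | alkylzinc iodide from F2 | COc1ccc(COC(=O)C[C@@H](CC(=O)SCC)C(=O)O[C@@H](C)[C@H](O[Si](C)(C)C(C)(C)C)/C=C\C(=O)O[C@@H](C)CC[Zn]I)cc1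
F4 | step 14 | 4-methoxybenzyl ester of 21 | COc1ccc(COC(=O)C[C@H]2CC(=O)CC[C@H](C)OC(=O)/C=C\[C@@H](O[Si](C)(C)C(C)(C)C)[C@H](C)OC2=O)cc1
F5 | step 5 | (2S)-4-(tosyloxy)butan-2-yl (5S)-4-oxo-5-[(triethylsilyl)oxy]hex-2-ynoate | C[C@H](O[Si](CC)(CC)CC)C(=O)C#CC(=O)O[C@@H](C)CCOS(=O)(=O)c1ccc(C)cc1
F6 | step 15 | acid chloride of 21 | ClC(=O)C[C@H]1CC(=O)CC[C@H](C)OC(=O)/C=C\[C@@H](O[Si](C)(C)C(C)(C)C)[C@H](C)OC1=O
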